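## Structural features

The target is a dearomatised acylphloroglucinol. Its core is a cyclohexa-2,4-dienone (C4a, C5, C6, C7, C8, C8a in chromanone numbering) fused along C4a–C8a to a 2,3-dimethyl-2,3-dihydropyran-4-one (O1, C2, C3, C4). The carbocycle carries an enolic hydroxyl at C5, a ketone at C7, C3 of an octanoic acid chain at C6 and a quaternary carbon at C8. C8 holds a prenyl group and, through one methylene, a 2,2-dimethylcyclobutane whose second substituent, isopropenyl, is cis to that methylene across the ring. The six stereocentres fall into four sets that cannot relay to one another: C2/C3 (adjacent, trans, R,R), the quaternary C8 (R), the side-chain carbon (S), and the two cyclobutane methines (cis, separated by the C(CH3)2 carbon). Fragile elements are the isopropenylcyclobutane (protonation leads to cyclobutylcarbinyl ring expansion), the prenyl group beside an enolised tricarbonyl array (acid closes chromans), the pyranone (C3 epimerisable, O1–C2 open to retro-oxa-Michael cleavage in base) and the hydroxy acid, which lactonises onto a neighbouring ring oxygen. The real difficulty lies in the core: three oxygens and three carbons of a symmetrical phloroglucinol must each take a different role, and C8 must become a quaternary stereocentre by dearomatisation with no control element nearby. The key step exploits the cyclobutane: its C(CH3)2 carbon lies between the CH that carries the CH2 link and the CH that carries isopropenyl, with a ring CH2 closing the square. This is the imprint of a dimethylketene unit added across the C=C of an allyl arene, the ketene carbonyl carbon becoming the isopropenyl-bearing carbon.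

## Logic of the disconnections

26 ⇒ 22 + 23. The C8–CH2 bond to the prenyl group is cut; with it the carboxyl group is closed back onto O7 and O5 is capped with silicon. C8 is the only sp3 carbon of the carbocycle, so this cut restores an aromatic ring and removes the quaternary stereocentre. The gain is the largest of the analysis: a flat, fully substituted arene 22 in which the acid is masked as a lactone. Forward, the lactone must be opened to free the O7 oxide, carbon C8 (not C6 or oxygen) must be alkylated, and one ring face must be chosen by the catalyst; the silyl ether on O5 and the branched chain on C6 are there to shield C6.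

22 ⇒ 21. The O1–C2 bond of the pyranone is cut (retro-oxa-Michael). This removes a ring and both of its stereocentres and leaves an aryl enone. The cut is dictated by the trans-2,3-dimethyl pattern, the thermodynamic outcome of oxygen addition to a 2-methylbut-2-enoyl group followed by protonation. Forward, only O1 may add, which is why O5 carries silicon and O7 is acylated in 21; the enone face must be chosen by a chiral base and C3 settled by equilibration.

21 ⇒ 20 ⇒ 18 + 19. The lactone is taken down to lactol 20, then the C6–side-chain bond and the acetal C–O7 bond are cut. C6 is the last free carbon of an acylphloroglucinol and a vinylogous enol carbon, so the chain is best delivered as the eight-carbon electrophile 19, whose β-carbon becomes the side-chain stereocentre. This removes the whole side chain and one stereocentre. Forward, conjugate (not carbonyl) addition with face control is required, and the enone of 18 must stay open until the next step.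

18 ⇒ 16 + 17 ⇒ 15. The bond between the ketone carbon and the alkenyl carbon is cut, so that the acyl group arises from an aldehyde C–H bond and the four-carbon unit 17; the ring–CHO bond of 16 is cut in turn. The reason is the isopropenylcyclobutane: once it is present, ring acylation with acid chlorides and Lewis or Brønsted acids is excluded, and these two cuts need no acid. Forward, the formyl group must enter ortho to a free hydroxyl, and addition across the triple bond must be syn to give the E enone.

15 ⇒ 14 ⇒ 13. The O5–Si bond and then the three ester C–O bonds are cut. The silyl group is the single regiochemical decision of the synthesis: O5 is para to the alkyl group and is the only hydroxyl of 14 without an ortho substituent, whereas O1 and O7 stay equivalent until the ring is substituted. Forward, the silylation must be site-selective and the esters must come off without acid.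

13 ⇒ 12 ⇒ 11 ⇒ 10. The terminal CH2 of the isopropenyl group is cut (methylenation of a methyl ketone), then the two-carbon acetyl unit is traced back through enol ether 11 to the ring ketone of 10. This trades the isopropenyl-bearing stereocentre for a carbonyl group. The cis geometry returns in the forward sense because the ring carbon is protonated from the face away from the arylmethyl group and the cis ketone is also the more stable epimer. The ylides must leave three aryl esters intact, hence hindered pivalates.

10 ⇒ 4 + 7. Two bonds of the four-membered ring are cut: C(CH3)2–CH(CH2Ar) and C(=O)–CH2. This is the retron of a ketene-plus-alkene [2+2] addition; it dissolves the strained ring and its first stereocentre into 4 and 7. Forward, the ketene equivalent must be electrophilic enough for an unactivated terminal alkene, must place the gem-dimethyl carbon next to the substituted alkene carbon, and must select one alkene face. The arene must not compete, which is why 4 is kept as the triester and not redesigned with a donor group; the oxygen differentiation is added later, at 15.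

4 ⇒ 3 ⇒ 1 + 2 and 7 ⇒ 5 + 6. Ester C–O bonds, the aryl–allyl C–C bond and the amide C–N bond are cut, ending in four commercial compounds. C-allylation of 1 must stop at the mono stage, which is handled by using 1 in excess.

## Other disconnections considered

Alternative 1: The cut is through the C2–C3 bond and the O1–C8a bond of the pyranone, on the dearomatised core. In the forward key step, ketone A2 (a seco-pyranone of the enol lactone of 26, with a propanoyl group on C4a and a methoxy group on C8a) would be converted into its silyl dienol ether A3. A3 is a 1-methoxy-3-silyloxy diene in which C4a=C8a is one of the two double bonds. A hetero-Diels–Alder reaction of A3 with acetaldehyde A4 under a chiral Lewis acid, followed by loss of the methoxy and silyl groups, would give A1, from which 26 follows by lactone hydrolysis.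
- In its favour: the ring oxygen can only enter at the methoxy-bearing carbon, so the question of which phenolic oxygen closes the pyranone never arises. On this point the alternative is better than the chosen plan, which needs a silyl block on O5 (step 9) to answer it. C2 and C3 arise together under reagent control, and A1 is one step from 26.
- Against it here: A2 requires C8 to be quaternary already, C4a to be C-propanoylated and C8a to be O-methylated selectively. The dearomatisation therefore comes earlier, on a less differentiated substrate, and the ring acylation needs a non-acidic solution just as in the chosen plan. The diene terminus C8a is fully substituted, cross-conjugated to two carbonyl groups and next to the quaternary centre; it should be sluggish, and the facial outcome should depend on the match between catalyst and C8. The enol lactone and two acid-sensitive alkenes must survive the Lewis acid.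
- Comparison: structurally this step builds the pyranone and its two stereocentres, while the keteniminium step builds the strained cyclobutane and one stereocentre. The alternative leaves the cyclobutane to other means, so it could replace steps 10, 11 and 14 but not step 4. Mechanistically it is a [4+2] process (concerted or aldol-then-cyclise) against a polar [2+2]; both are reagent-controlled. In step count it is equal: acylation, enol silylation and cycloaddition against formylation, hydroacylation and oxa-Michael closure.

Alternative 2: The cut is through the C1–C2 and C3–C4 bonds of the phloroglucinol ring (arene numbering with the alkyl group on C2), that is, the aromatic ring itself. In the forward key step, 3-ethoxycyclobut-2-en-1-one A6 would be heated with siloxyalkyne A7, which already carries the finished cyclobutylmethyl group. Electrocyclic opening of A6 to a vinylketene, [2+2] addition to the ynol ether, opening of the new cyclobutenone and six-electron closure would give phenol A5.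
- In its favour: A5 has three different oxygens (a free hydroxyl and a silyl ether flanking the alkyl group, an ethyl ether para to it), fixed by the polarity of the two partners. This is better than the chosen plan, where the differentiation rests on a sterically controlled monosilylation. The conditions are neutral and thermal, which suits the isopropenylcyclobutane, and the approach is convergent.
- Against it here: no stereocentre is formed, and both cyclobutane stereocentres must already be in A7. Making A7 (ester-to-ynolate homologation and O-silylation of a cyclobutylacetic ester) has to follow a cyclobutane synthesis of its own. The para oxygen arrives as an ethyl ether; its cleavage calls for boron halides or hot thiolate, which the isopropenyl group and later the prenyl group would not tolerate.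
- Comparison: structurally it spends the key step on the flat ring that holds no stereochemistry, whereas the chosen step makes the strained ring and sets the first stereocentre. Mechanistically it is a cascade of four pericyclic events with no reagent at all, which is equal to or better than the keteniminium step in operational simplicity. In step economy it is worse overall: the seven steps that lead to the cyclobutane are not saved, and the ynol ether and the ether cleavage are added.

Alternative 3: The cut is through the bond from C6 to the side-chain carbon and the lactone C–O bond to O7. In the forward key step, chromanone A9 (5,7-dihydroxy, one free ring carbon, C6) would react with (2E)-oct-2-enal A10 (the same enal as 19) under a chiral triazolium-derived carbene and an oxidant. The unsaturated acyl azolium would be attacked at its β-carbon by C6, and the acyl group would then pass to the neighbouring oxygen, giving lactone A8.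
- In its favour: C–C bond, stereocentre and lactone at the acid oxidation level arise in one step on a substrate with a single reactive carbon. This is better than steps 12 and 13 of the chosen plan, which need two operations (lactol, then oxidation) for the same result. A8 is the desilylated form of 22, so the two plans converge.
- Against it here: the phenol is an electron-rich, chelated hydroxy ketone exposed to an oxidant. O-acylation without C–C bond formation competes for phenols less enol-like than naphthols. The lactone may close on O5 or O7. A9 itself needs the same regiocontrolled pyranone closure, and with O5 free in A8 the later prenylation has only the branched chain to keep it away from C6.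
- Comparison: structurally this step sets one isolated stereocentre on the periphery and does nothing for the cyclobutane, so it competes with steps 12 and 13, not with step 4. Mechanistically, acyl azolium and iminium catalysis are two oxidation levels of the same conjugate addition, with comparable expected selectivity. In step economy the alternative is one step shorter for this fragment, and its redox-neutral form is kept as the fallback for step 12.

Key step: step 4

Assumption: the sense of induction of the chiral amide (step 4), the prolinol catalyst (step 12), quinine (step 14) and the palladium ligand (step 15) is assigned by analogy with the usual models; if one proves opposite, its antipode (quinidine for quinine) is used and nothing else changes.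

## Steps

Step 1
Reactants: 1 phloroglucinol; 2 allyl bromide
Product: 3 2-allylphloroglucinol
Conditions: DBU, THF, 0 °C → rt (1 in threefold excess, recovered)
Reagents that add atoms: none
Why: Phloroglucinol behaves as a vinylogous enol, so under an amidine base in THF the soft allylic halide is taken up at carbon (C-allylation of a phenol). The excess of 1 suppresses di- and tri-allylation.

Step 2
Reactants: 3 2-allylphloroglucinol
Product: 4 2-allylphloroglucinol tripivalate
Conditions: t-BuCOCl, pyridine, DMAP (cat.), CH2Cl2, 0 °C → rt
Reagents that add atoms: pivaloyl chloride, CC(C)(C)C(=O)Cl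
Why: DMAP-catalysed O-acylation of all three phenols. The pivalates make the arene electron-poor and hindered for the cycloaddition and resist the ylides of steps 5 and 7; a donor-type or differentiated protecting pattern is deliberately not introduced at this stage.

Step 3
Reactants: 5 (2S,5S)-2,5-dimethylpyrrolidine; 6 isobutyryl chloride
Product: 7 1-[(2S,5S)-2,5-dimethylpyrrolidin-1-yl]-2-methylpropan-1-one
Conditions: Et3N, CH2Cl2, 0 °C → rt
Reagents that add atoms: none
Why: N-acylation of the secondary amine by the acid chloride (amide formation); the stereocentres are not involved.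

Step 4
Reactants: 4 2-allylphloroglucinol tripivalate; 7 chiral isobutyramide
Product: 10 (3S)-2,2-dimethyl-3-{[2,4,6-tris(2,2-dimethylpropanoyloxy)phenyl]methyl}cyclobutan-1-one, via keteniminium triflate 8 (not isolated), via cyclobutaniminium triflate 9 (not isolated)
Conditions: (CF3SO2)2O, 2,6-di-tert-butyl-4-methylpyridine, ClCH2CH2Cl, −20 → 80 °C; then H2O, THF, 50 °C
Reagents that add atoms: water, O
Why: Triflic anhydride O-sulfonylates amide 7 and the hindered pyridine removes the α-proton, giving keteniminium salt 8, whose central carbon is a far stronger electrophile than that of a ketene. The terminal CH2 of the allyl group of 4 attacks that carbon, placing positive charge on the internal carbon, and the enamine-like C(CH3)2 carbon then collapses onto it; the four-membered ring is thus closed by a polar, asynchronous [2+2] cycloaddition (two bonds in one event, not the cyclisation of a preformed chain), and water hydrolyses cyclobutaniminium salt 9 to ketone 10. This polarity fixes the regiochemistry: the gem-dimethyl carbon ends next to the carbon that carries the arylmethyl group, as the target requires. The single new stereocentre (C3 of 10) is set by reagent control: in the C2-symmetric trans-2,5-dimethylpyrrolidinium unit one methyl group shields the same face of the ketene terminus in either rotamer, so the alkene is engaged from one enantiotopic face. The step needs chemoselectivity for the alkene over the arene, and the three electron-withdrawing, bulky pivalates secure it by suppressing Friedel–Crafts acylation and aryl participation in the cationic intermediate. The closest known reaction type is the keteniminium–alkene [2+2] cycloaddition of isobutyramide-derived salts with unactivated 1-alkenes, including its variant with C2-symmetric pyrrolidine amides.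

Step 5
Reactants: 10 cyclobutanone tripivalate
Product: 11 2-{[(1R)-3-(1-methoxyethylidene)-2,2-dimethylcyclobutyl]methyl}benzene-1,3,5-triyl tris(2,2-dimethylpropanoate) (E/Z mixture)
Conditions: Ph3P(+)CH(CH3)OCH3 Cl(−), KN(SiMe3)2, THF, −78 → 0 °C
Reagents that add atoms: (1-methoxyethyl)triphenylphosphonium chloride, COC(C)[P+](c1ccccc1)(c1ccccc1)c1ccccc1.[Cl-]
Why: Wittig reaction with an α-methoxyalkylidene ylide; cyclobutanones are reactive toward ylides despite the adjacent quaternary carbon, and hindered, non-enolisable pivalates are poor acyl donors toward the ylide. The E/Z ratio is irrelevant because the enol ether is hydrolysed next.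

Step 6
Reactants: 11 enol ether
Product: 12 2-{[(1R,3R)-3-acetyl-2,2-dimethylcyclobutyl]methyl}benzene-1,3,5-triyl tris(2,2-dimethylpropanoate) (cis)
Conditions: 2 M HCl, THF, rt; then DBU (cat.), toluene, rt
Reagents that add atoms: water, O
Why: Acid hydrolysis of the enol ether: the ring carbon is protonated from the face opposite the arylmethyl group, which gives the cis ketone, and the oxocarbenium ion is then hydrolysed. The cis isomer, with both substituents pseudo-equatorial, is also the expected thermodynamic one, so brief DBU equilibration converges on 12; this sets the second cyclobutane stereocentre under substrate control.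

Step 7
Reactants: 12 cis-acetyl tripivalate
Product: 13 2-{[(1R,3S)-2,2-dimethyl-3-(prop-1-en-2-yl)cyclobutyl]methyl}benzene-1,3,5-triyl tris(2,2-dimethylpropanoate) (cis)
Conditions: Ph3P(+)CH3 Br(−), KN(SiMe3)2, THF, 0 °C → rt
Reagents that add atoms: methyltriphenylphosphonium bromide, C[P+](c1ccccc1)(c1ccccc1)c1ccccc1.[Br-]
Why: Wittig methylenation of a methyl ketone; the α-stereocentre is already in its preferred configuration, so the basic ylide cannot erode it, and the hindered pivalates are not attacked.

Step 8
Reactants: 13 isopropenyl tripivalate
Product: 14 2-{[(1R,3S)-2,2-dimethyl-3-(prop-1-en-2-yl)cyclobutyl]methyl}benzene-1,3,5-triol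
Conditions: NaOMe, MeOH, 40 °C, argon; then AcOH
Reagents that add atoms: none
Why: Base-mediated transesterification (Zemplén type) frees the three phenols as phenoxides under argon. From here on no strong acid is used, because protonation of the isopropenyl group would trigger cyclobutylcarbinyl ring expansion.

Step 9
Reactants: 14 triol
Product: 15 2-{[(1R,3S)-2,2-dimethyl-3-(prop-1-en-2-yl)cyclobutyl]methyl}-5-[tri(propan-2-yl)silyloxy]benzene-1,3-diol
Conditions: i-Pr3SiCl (1.05 equiv), imidazole, DMF, −20 °C
Reagents that add atoms: chlorotri(propan-2-yl)silane, CC(C)[Si](Cl)(C(C)C)C(C)C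
Why: Silylation of a phenol with a bulky chlorosilane, which should select the one hydroxyl (O5, para to the alkyl group) that has no ortho substituent; the two flanked hydroxyls are equivalent. This block on O5 is what later forces the pyranone to close on O1 and keeps alkylation away from C6.

Step 10
Reactants: 15 silyl ether diol
Product: 16 2,4-dihydroxy-3-{[(1R,3S)-2,2-dimethyl-3-(prop-1-en-2-yl)cyclobutyl]methyl}-6-[tri(propan-2-yl)silyloxy]benzaldehyde
Conditions: MgCl2, Et3N, (CH2O)n, THF, 65 °C
Reagents that add atoms: paraformaldehyde (as formaldehyde), C=O
Why: Casnati–Skattebøl ortho-formylation: the magnesium phenoxide delivers formaldehyde to the ortho carbon and a second equivalent oxidises the benzylic alkoxide. The two free ring carbons of 15 are equivalent, the formyl group deactivates the ring against a second entry, and no acid is involved.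

Step 11
Reactants: 16 salicylaldehyde; 17 but-2-yne
Product: 18 (2E)-1-(2,4-dihydroxy-3-{[(1R,3S)-2,2-dimethyl-3-(prop-1-en-2-yl)cyclobutyl]methyl}-6-[tri(propan-2-yl)silyloxy]phenyl)-2-methylbut-2-en-1-one
Conditions: [Rh(cod)Cl]2 (2.5 mol %), dppf (5 mol %), Na2CO3 (10 mol %), toluene, 80 °C, sealed tube
Reagents that add atoms: none
Why: Chelation-assisted hydroacylation of an internal alkyne by a salicylaldehyde: the phenoxide-bound rhodium inserts into the aldehyde C–H bond and the acyl rhodium hydride adds syn across 17, giving the E (tigloyl) enone. The hindered 1,1-disubstituted alkene of the cyclobutane should not compete, and the acyl group is installed without any acid.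

Step 12
Reactants: 18 tigloyl phenol; 19 (2E)-oct-2-enal
Product: 20 (4S)-7-hydroxy-6-[(2E)-2-methylbut-2-enoyl]-4-pentyl-8-{[(1R,3S)-2,2-dimethyl-3-(prop-1-en-2-yl)cyclobutyl]methyl}-5-[tri(propan-2-yl)silyloxy]-3,4-dihydro-2H-chromen-2-ol (anomeric mixture)
Conditions: (R)-α,α-diphenylprolinol trimethylsilyl ether (20 mol %), PhCO2H (20 mol %), toluene, 0 °C
Reagents that add atoms: none
Why: Iminium-ion catalysis: the only free ring carbon of the acylphloroglucinol, a vinylogous enol carbon like that of a cyclic 1,3-dicarbonyl or a naphthol, adds to the β-carbon of the unsaturated iminium ion (Friedel–Crafts-type conjugate addition) and the neighbouring free hydroxyl closes the lactol. The diarylsilyloxymethyl group shields one face of the s-trans E-iminium ion, so the ring carbon adds to the open face and sets the side-chain stereocentre (S); the buffered amine is too weak a base to close the enone prematurely.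

Step 13
Reactants: 20 lactol
Product: 21 (4S)-7-hydroxy-6-[(2E)-2-methylbut-2-enoyl]-4-pentyl-8-{[(1R,3S)-2,2-dimethyl-3-(prop-1-en-2-yl)cyclobutyl]methyl}-5-[tri(propan-2-yl)silyloxy]-3,4-dihydro-2H-chromen-2-one
Conditions: Dess–Martin periodinane, pyridine, CH2Cl2, 0 °C → rt
Reagents that add atoms: none
Why: Oxidation of a lactol to a lactone by a hypervalent iodine reagent under buffered, non-acidic conditions. The only free phenol is hydrogen-bonded to the ketone and inert, and no stereocentre is touched (the anomeric centre disappears).

Step 14
Reactants: 21 tigloyl lactone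
Product: 22 (2R,3R,6S)-2,3-dimethyl-6-pentyl-10-{[(1R,3S)-2,2-dimethyl-3-(prop-1-en-2-yl)cyclobutyl]methyl}-5-[tri(propan-2-yl)silyloxy]-2,3,6,7-tetrahydro-4H,8H-pyrano[3,2-g]chromene-4,8-dione
Conditions: quinine (1 equiv), PhCl, 15 °C; then Et3N, CH2Cl2, rt
Reagents that add atoms: none
Why: Cinchona-alkaloid-mediated intramolecular oxa-Michael addition (6-endo-trig) of the ortho hydroxyl to the 2-methylbut-2-enoyl group, the known route to 2,3-dimethylchroman-4-ones; only O1 can add because O5 is silylated and O7 acylated. Quinine, ion-paired with the phenoxide, selects the face of the β-carbon and sets C2 (R); C3 is then set under thermodynamic control by triethylamine-mediated enolisation to the trans (diequatorial) isomer.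

Step 15
Reactants: 22 tricyclic lactone; 23 prenyl acetate
Product: 26 (3S)-3-[(2R,3R,8R)-5-hydroxy-2,3-dimethyl-8-(3-methylbut-2-en-1-yl)-4,7-dioxo-8-{[(1R,3S)-2,2-dimethyl-3-(prop-1-en-2-yl)cyclobutyl]methyl}-3,4,7,8-tetrahydro-2H-chromen-6-yl]octanoic acid (CNP0208815.1), via ring-opened dipotassium salt 24 (not isolated), via silyl dienol ether carboxylate 25 (not isolated)
Conditions: KOSiMe3 (2.1 equiv), THF, 0 °C; then Pd2(dba)3·CHCl3 (2.5 mol %), (1R,2R)-N,N′-bis(2-diphenylphosphinobenzoyl)cyclohexane-1,2-diamine (7.5 mol %), 23, THF, 0 °C → rt; then AcOH/THF/H2O, rt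
Reagents that add atoms: potassium trimethylsilanolate, C[Si](C)(C)[O-].[K+]
Why: KOSiMe3 opens the aryl lactone to carboxylate-phenoxide 24, and zerovalent palladium ionises 23 to a π-prenyl complex that is attacked at its unsubstituted terminus by C8, the carbon ortho to the O7 oxide (Tsuji–Trost dearomative C-allylation of a phenoxide). C6 is shielded by the branched chain and the silyl ether, and O-prenyl ethers or esters re-ionise under the catalyst, so material should funnel to the C–C product. The new quaternary stereocentre has no useful neighbour and is set by the chiral diphosphine ligand (catalyst control); aqueous acetic acid then protonates the carboxylate and hydrolyses the silyl dienol ether of 25 to the C5 enol.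

## Compound list

1 | phloroglucinol (benzene-1,3,5-triol) | Oc1cc(O)cc(O)c1 | starting material
2 | allyl bromide (3-bromoprop-1-ene) | C=CCBr | starting material
3 | 2-allylphloroglucinol (2-(prop-2-en-1-yl)benzene-1,3,5-triol) | C=CCc1c(O)cc(O)cc1O | intermediate
4 | 2-allylphloroglucinol tripivalate (2-(prop-2-en-1-yl)benzene-1,3,5-triyl tris(2,2-dimethylpropanoate)) | C=CCc1c(OC(=O)C(C)(C)C)cc(OC(=O)C(C)(C)C)cc1OC(=O)C(C)(C)C | intermediate
5 | (2S,5S)-2,5-dimethylpyrrolidine | C[C@H]1CC[C@H](C)N1 | starting material
6 | isobutyryl chloride (2-methylpropanoyl chloride) | CC(C)C(Cl)=O | starting material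
7 | 1-[(2S,5S)-2,5-dimethylpyrrolidin-1-yl]-2-methylpropan-1-one | C[C@H]1CC[C@H](C)N1C(=O)C(C)C | intermediate
8 | (2S,5S)-2,5-dimethyl-1-(2-methylprop-1-en-1-ylidene)pyrrolidin-1-ium trifluoromethanesulfonate (keteniminium triflate) | CC(C)=C=[N+]1[C@@H](C)CC[C@@H]1C.[O-]S(=O)(=O)C(F)(F)F | intermediate
9 | (2S,5S)-1-[(3S)-2,2-dimethyl-3-{[2,4,6-tris(2,2-dimethylpropanoyloxy)phenyl]methyl}cyclobutylidene]-2,5-dimethylpyrrolidin-1-ium trifluoromethanesulfonate (cyclobutaniminium triflate) | CC(C)(C)C(=O)Oc1cc(OC(=O)C(C)(C)C)c(C[C@H]2CC(=[N+]3[C@@H](C)CC[C@@H]3C)C2(C)C)c(OC(=O)C(C)(C)C)c1.[O-]S(=O)(=O)C(F)(F)F | intermediate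
10 | (3S)-2,2-dimethyl-3-{[2,4,6-tris(2,2-dimethylpropanoyloxy)phenyl]methyl}cyclobutan-1-one | CC(C)(C)C(=O)Oc1cc(OC(=O)C(C)(C)C)c(C[C@H]2CC(=O)C2(C)C)c(OC(=O)C(C)(C)C)c1 | intermediate
11 | 2-{[(1R)-3-(1-methoxyethylidene)-2,2-dimethylcyclobutyl]methyl}benzene-1,3,5-triyl tris(2,2-dimethylpropanoate) (E/Z mixture) | CC(C)(C)C(=O)Oc1cc(OC(=O)C(C)(C)C)c(C[C@H]2CC(=C(C)OC)C2(C)C)c(OC(=O)C(C)(C)C)c1 | intermediate
12 | 2-{[(1R,3R)-3-acetyl-2,2-dimethylcyclobutyl]methyl}benzene-1,3,5-triyl tris(2,2-dimethylpropanoate) (cis) | CC(C)(C)C(=O)Oc1cc(OC(=O)C(C)(C)C)c(C[C@H]2C[C@@H](C(C)=O)C2(C)C)c(OC(=O)C(C)(C)C)c1 | intermediate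
13 | 2-{[(1R,3S)-2,2-dimethyl-3-(prop-1-en-2-yl)cyclobutyl]methyl}benzene-1,3,5-triyl tris(2,2-dimethylpropanoate) (cis) | CC(C)(C)C(=O)Oc1cc(OC(=O)C(C)(C)C)c(C[C@H]2C[C@@H](C(C)=C)C2(C)C)c(OC(=O)C(C)(C)C)c1 | intermediate
14 | 2-{[(1R,3S)-2,2-dimethyl-3-(prop-1-en-2-yl)cyclobutyl]methyl}benzene-1,3,5-triol | Oc1cc(O)c(C[C@H]2C[C@@H](C(C)=C)C2(C)C)c(O)c1 | intermediate
15 | 2-{[(1R,3S)-2,2-dimethyl-3-(prop-1-en-2-yl)cyclobutyl]methyl}-5-[tri(propan-2-yl)silyloxy]benzene-1,3-diol | CC(C)[Si](Oc1cc(O)c(C[C@H]2C[C@@H](C(C)=C)C2(C)C)c(O)c1)(C(C)C)C(C)C | intermediate
16 | 2,4-dihydroxy-3-{[(1R,3S)-2,2-dimethyl-3-(prop-1-en-2-yl)cyclobutyl]methyl}-6-[tri(propan-2-yl)silyloxy]benzaldehyde | O=Cc1c(O)c(C[C@H]2C[C@@H](C(C)=C)C2(C)C)c(O)cc1O[Si](C(C)C)(C(C)C)C(C)C | intermediate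
17 | but-2-yne | CC#CC | starting material
18 | (2E)-1-(2,4-dihydroxy-3-{[(1R,3S)-2,2-dimethyl-3-(prop-1-en-2-yl)cyclobutyl]methyl}-6-[tri(propan-2-yl)silyloxy]phenyl)-2-methylbut-2-en-1-one | C/C=C(\C)C(=O)c1c(O)c(C[C@H]2C[C@@H](C(C)=C)C2(C)C)c(O)cc1O[Si](C(C)C)(C(C)C)C(C)C | intermediate
19 | (2E)-oct-2-enal | CCCCC/C=C/C=O | starting material
20 | (4S)-7-hydroxy-6-[(2E)-2-methylbut-2-enoyl]-4-pentyl-8-{[(1R,3S)-2,2-dimethyl-3-(prop-1-en-2-yl)cyclobutyl]methyl}-5-[tri(propan-2-yl)silyloxy]-3,4-dihydro-2H-chromen-2-ol (anomeric mixture) | C/C=C(\C)C(=O)c1c(O)c(C[C@H]3C[C@@H](C(C)=C)C3(C)C)c2OC(O)C[C@H](CCCCC)c2c1O[Si](C(C)C)(C(C)C)C(C)C | intermediate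
21 | (4S)-7-hydroxy-6-[(2E)-2-methylbut-2-enoyl]-4-pentyl-8-{[(1R,3S)-2,2-dimethyl-3-(prop-1-en-2-yl)cyclobutyl]methyl}-5-[tri(propan-2-yl)silyloxy]-3,4-dihydro-2H-chromen-2-one | C/C=C(\C)C(=O)c1c(O)c(C[C@H]3C[C@@H](C(C)=C)C3(C)C)c2OC(=O)C[C@H](CCCCC)c2c1O[Si](C(C)C)(C(C)C)C(C)C | intermediate
22 | (2R,3R,6S)-2,3-dimethyl-6-pentyl-10-{[(1R,3S)-2,2-dimethyl-3-(prop-1-en-2-yl)cyclobutyl]methyl}-5-[tri(propan-2-yl)silyloxy]-2,3,6,7-tetrahydro-4H,8H-pyrano[3,2-g]chromene-4,8-dione (linear tricycle: chromanone on O1/C4a, dihydrocoumarin lactone on O7/C6) | O=C1C[C@H](CCCCC)c2c(O1)c(C[C@H]1C[C@@H](C(C)=C)C1(C)C)c1O[C@H](C)[C@@H](C)C(=O)c1c2O[Si](C(C)C)(C(C)C)C(C)C | intermediate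
23 | prenyl acetate (3-methylbut-2-en-1-yl acetate) | CC(=O)OCC=C(C)C | starting material
24 | dipotassium (3S)-3-[(2R,3R)-2,3-dimethyl-7-oxido-4-oxo-8-{[(1R,3S)-2,2-dimethyl-3-(prop-1-en-2-yl)cyclobutyl]methyl}-5-[tri(propan-2-yl)silyloxy]-3,4-dihydro-2H-chromen-6-yl]octanoate | [K+].[K+].[O-]C(=O)C[C@H](CCCCC)c1c([O-])c(C[C@H]2C[C@@H](C(C)=C)C2(C)C)c2O[C@H](C)[C@@H](C)C(=O)c2c1O[Si](C(C)C)(C(C)C)C(C)C | intermediate
25 | potassium (3S)-3-[(2R,3R,8R)-2,3-dimethyl-8-(3-methylbut-2-en-1-yl)-4,7-dioxo-8-{[(1R,3S)-2,2-dimethyl-3-(prop-1-en-2-yl)cyclobutyl]methyl}-5-[tri(propan-2-yl)silyloxy]-3,4,7,8-tetrahydro-2H-chromen-6-yl]octanoate | [K+].C=C(C)[C@@H]1C[C@H](C[C@@]2(CC=C(C)C)C(=O)C([C@@H](CCCCC)CC(=O)[O-])=C(O[Si](C(C)C)(C(C)C)C(C)C)C3=C2O[C@H](C)[C@@H](C)C3=O)C1(C)C | intermediate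
26 | (3S)-3-[(2R,3R,8R)-5-hydroxy-2,3-dimethyl-8-(3-methylbut-2-en-1-yl)-4,7-dioxo-8-{[(1R,3S)-2,2-dimethyl-3-(prop-1-en-2-yl)cyclobutyl]methyl}-3,4,7,8-tetrahydro-2H-chromen-6-yl]octanoic acid (CNP0208815.1) | C=C(C)[C@@H]1C[C@H](C[C@@]2(CC=C(C)C)C(=O)C([C@@H](CCCCC)CC(=O)O)=C(O)C3=C2O[C@H](C)[C@@H](C)C3=O)C1(C)C | target

## Step count and least certain steps

Total step count: 15. Longest linear sequence: 14 steps (steps 1, 2 and 4 to 15); step 3 is a one-step branch.

Step 4 (key step). What may go wrong: incomplete discrimination between the two alkene faces, because a monosubstituted alkene offers little steric contrast to the chiral iminium unit, and slow cycloaddition that leaves the keteniminium salt time to decompose. Fallback: 4 is combined with the keteniminium salt from achiral N,N-dimethyl-2-methylpropanamide (triflic anhydride, hindered pyridine, then water), which should give the racemic cyclobutanone F1. Its enantiomers are separated by preparative chromatography on a chiral stationary phase, and the (S) enantiomer re-enters the route as 10.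

Step 5. What may go wrong: enolisation of the cyclobutanone by the strongly basic alkoxy ylide, slow addition next to the quaternary carbon, or acyl transfer from an aryl pivalate to the ylide. Fallback: 10 is treated with ethylidenetriphenylphosphorane to give the ethylidenecyclobutane F2. Hydroboration (BH3·THF, then NaBO3·4H2O) places boron on the exocyclic carbon and hydrogen on the ring carbon from the face away from the arylmethyl group, giving the secondary alcohol F3 with the cis ring geometry. Dess–Martin oxidation returns to the route at 12.

Step 9. What may go wrong: silylation of a flanked hydroxyl or double silylation, since the site selectivity rests on steric hindrance alone. Fallback: the differentiation is made at the ester stage instead. Starting from 13, controlled methanolysis (K2CO3, MeOH, 0 °C) cleaves the least hindered pivalate, the one para to the alkyl group, to give the 5-hydroxy dipivalate F4. Silylation of its only hydroxyl (i-Pr3SiOSO2CF3, 2,6-lutidine) gives the silyl ether dipivalate F5. Reductive removal of the two remaining pivalates (i-Bu2AlH, CH2Cl2, −78 °C), which spares the aryl silyl ether, returns to the route at 15.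

Step 12. What may go wrong: addition to the iminium carbon instead of the β-carbon, followed by dehydration and electrocyclisation to a 2H-chromene; slow reaction of a ring deactivated by the ketone; or premature base-induced closure of the enone. Fallback: 18 is annulated with oct-2-ynal under a chiral aminoindanol-derived triazolium carbene catalyst (redox-neutral formation of the unsaturated acyl azolium, conjugate addition of C6, acyl transfer to O7). This gives the lactone directly and returns to the route at 21; the fallback makes no new compound (entry F0).

Step 15. What may go wrong: alkylation at oxygen or at C6, attack at the substituted terminus of the π-prenyl unit (reverse prenylation), re-closure of the lactone before alkylation, and above all poor facial selectivity at C8, for which only the ligand is responsible. Fallback: 22 is saponified with aqueous KOH (lactone opening and loss of the silyl group) and the resulting phenoxide carboxylate is alkylated in the same aqueous medium with prenyl bromide at 0 °C, the classical C-alkylative dearomatisation of phloroglucinol anions in water. After acidification this should give 26 together with its C8 epimer F6, from which it is separated by chromatography, so the fallback returns to the route at 26.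

## Further compounds

F1 | step 4 | racemic 2,2-dimethyl-3-{[2,4,6-tris(2,2-dimethylpropanoyloxy)phenyl]methyl}cyclobutan-1-one | CC(C)(C)C(=O)Oc1cc(OC(=O)C(C)(C)C)c(CC2CC(=O)C2(C)C)c(OC(=O)C(C)(C)C)c1
F2 | step 5 | 2-{[(1R)-3-ethylidene-2,2-dimethylcyclobutyl]methyl}benzene-1,3,5-triyl tris(2,2-dimethylpropanoate) (E/Z mixture) | CC(C)(C)C(=O)Oc1cc(OC(=O)C(C)(C)C)c(C[C@H]2CC(=CC)C2(C)C)c(OC(=O)C(C)(C)C)c1
F3 | step 5 | 2-{[(1R,3R)-3-(1-hydroxyethyl)-2,2-dimethylcyclobutyl]methyl}benzene-1,3,5-triyl tris(2,2-dimethylpropanoate) (cis, carbinol epimers) | CC(C)(C)C(=O)Oc1cc(OC(=O)C(C)(C)C)c(C[C@H]2C[C@@H](C(C)O)C2(C)C)c(OC(=O)C(C)(C)C)c1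
F4 | step 9 | 5-hydroxy-2-{[(1R,3S)-2,2-dimethyl-3-(prop-1-en-2-yl)cyclobutyl]methyl}-1,3-phenylene bis(2,2-dimethylpropanoate) | CC(C)(C)C(=O)Oc1cc(O)cc(OC(=O)C(C)(C)C)c1C[C@H]1C[C@@H](C(C)=C)C1(C)C
F5 | step 9 | 2-{[(1R,3S)-2,2-dimethyl-3-(prop-1-en-2-yl)cyclobutyl]methyl}-5-[tri(propan-2-yl)silyloxy]-1,3-phenylene bis(2,2-dimethylpropanoate) | CC(C)(C)C(=O)Oc1cc(O[Si](C(C)C)(C(C)C)C(C)C)cc(OC(=O)C(C)(C)C)c1C[C@H]1C[C@@H](C(C)=C)C1(C)C
F0 | step 12 | none | none
F6 | step 15 | C8 epimer of 26: (3S)-3-[(2R,3R,8S)-5-hydroxy-2,3-dimethyl-8-(3-methylbut-2-en-1-yl)-4,7-dioxo-8-{[(1R,3S)-2,2-dimethyl-3-(prop-1-en-2-yl)cyclobutyl]methyl}-3,4,7,8-tetrahydro-2H-chromen-6-yl]octanoic acid | C=C(C)[C@@H]1C[C@H](C[C@]2(CC=C(C)C)C(=O)C([C@@H](CCCCC)CC(=O)O)=C(O)C3=C2O[C@H](C)[C@@H](C)C3=O)C1(C)C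
A1 | alternative 1 | enol lactone of 26 (carboxyl closed onto the C5 enol oxygen) | C=C(C)[C@@H]1C[C@H](C[C@@]2(CC=C(C)C)C(=O)C3=C(OC(=O)C[C@@H]3CCCCC)C3=C2O[C@H](C)[C@@H](C)C3=O)C1(C)C
A2 | alternative 1 | seco-pyranone of A1 with a propanoyl group on C4a and a methoxy group on C8a | C=C(C)[C@@H]1C[C@H](C[C@@]2(CC=C(C)C)C(=O)C3=C(OC(=O)C[C@@H]3CCCCC)C(C(=O)CC)=C2OC)C1(C)C
A3 | alternative 1 | tert-butyldimethylsilyl dienol ether of A2 (1-methoxy-3-silyloxy diene) | C=C(C)[C@@H]1C[C@H](C[C@@]2(CC=C(C)C)C(=O)C3=C(OC(=O)C[C@@H]3CCCCC)C(C(O[Si](C)(C)C(C)(C)C)=CC)=C2OC)C1(C)C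
A4 | alternative 1 | acetaldehyde | CC=O
A5 | alternative 2 | 5-ethoxy-2-{[(1R,3S)-2,2-dimethyl-3-(prop-1-en-2-yl)cyclobutyl]methyl}-3-[tri(propan-2-yl)silyloxy]phenol | CCOc1cc(O)c(C[C@H]2C[C@@H](C(C)=C)C2(C)C)c(O[Si](C(C)C)(C(C)C)C(C)C)c1
A6 | alternative 2 | 3-ethoxycyclobut-2-en-1-one | CCOC1=CC(=O)C1
A7 | alternative 2 | {3-[(1R,3S)-2,2-dimethyl-3-(prop-1-en-2-yl)cyclobutyl]prop-1-yn-1-yloxy}tri(propan-2-yl)silane | CC(C)[Si](OC#CC[C@H]1C[C@@H](C(C)=C)C1(C)C)(C(C)C)C(C)C
A8 | alternative 3 | (2R,3R,6S)-5-hydroxy-2,3-dimethyl-6-pentyl-10-{[(1R,3S)-2,2-dimethyl-3-(prop-1-en-2-yl)cyclobutyl]methyl}-2,3,6,7-tetrahydro-4H,8H-pyrano[3,2-g]chromene-4,8-dione | O=C1C[C@H](CCCCC)c2c(O1)c(C[C@H]1C[C@@H](C(C)=C)C1(C)C)c1O[C@H](C)[C@@H](C)C(=O)c1c2O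
A9 | alternative 3 | (2R,3R)-5,7-dihydroxy-2,3-dimethyl-8-{[(1R,3S)-2,2-dimethyl-3-(prop-1-en-2-yl)cyclobutyl]methyl}-2,3-dihydro-4H-chromen-4-one | O=C1c2c(O)cc(O)c(C[C@H]3C[C@@H](C(C)=C)C3(C)C)c2O[C@H](C)[C@H]1C
A10 | alternative 3 | (2E)-oct-2-enal | CCCCC/C=C/C=O
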